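The readings were generated by integration from invented constants; the scatter is artificial.

Ash holds a small charge of Q, 0.012 M, against 3.7 mM of J. The length you want is Z over chains begun, and the runs show Z but not chains, so I bracket it.

| setting | teal | ochre | birch | ash |
|---|---|---|---|---|
| Q | 0.013 M | 0.059 M | 0.050 M | 0.012 M |
| E | 1.5 mM | 1.5 mM | 1.50 mM | 1.50 mM |
| J | 3.7 mM | 3.7 mM | 3.7 mM | 3.7 mM |
| remark | run made earlier | run made earlier |  |  |
| time |  |  | 30 min | 30 min |

| teal: time / min | teal: Z / % | ochre: time / min | ochre: Z / % |
|---|---|---|---|
| 1.33 | 7.5 | 4.00 | 25.6 |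
| 3.00 | 14.3 | 8.00 | 43.9 |
| 6.00 | 25.4 | 12.0 | 59.0 |
| 15.0 | 49.0 | 15.0 | 66.0 |

(standard deviation of a reading: 1 percentage point)
- which of the two ends with the longer chains by the average number of monomer units in a chain (chains begun, living or dead) ("neither" if they lie within 10%) (birch / ash / neither)
- average number of monomer units in a chain (chains begun, living or dead) at the end, birch
- average number of monomer units in a chain (chains begun, living or dead) at the end, ash
- the average divides the monomer in chains by the number of chains begun, living and dead together
- the numbers in the tables scatter with a standard deviation of 1 percentage point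
- candidate steps: Q + L -> Z + L; Q + J -> L + Z; L + E -> D; 2 J -> G
- the earlier runs do not show the number of chains; that part of a forecast is a guess

Freeze c_L, and Q falls pseudo-first-order at a rate proportional to c_L. Ochre reads 0.0719 min⁻¹ at its last reading. Teal's late stretch reads 0.0423 min⁻¹. Ochre's living ends cannot exceed its J, so the rates' ratio gives the living ceiling, read as the most c_L per J charged in teal: 0.588. Dead chains stand outside this ceiling. I use it for ash, whose Q is close to teal's.

Carrying these rates to 30 min:

Z: birch 44.2 mM, ash 8.75 mM

Floor, one chain per J charged: birch 12.0, ash 2.37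

Estimate for ash, living ends at the ceiling and dead chains uncounted: 4.03

Growth up to teal's first reading is at most the late rate times Q, so teal has at least this many chains:

0.244 mM

Roof, teal's fewest chains carried over: birch 181, ash 35.8

One scattered reading carries the roof, so it is loose. I commit to birch, near 12.0, against ash near 4.03.

The forecast says birch, with 13 for birch and 3 for ash: “J dimerisation cannot be pinned down, but it looks minor.” Both its lengths lie inside my brackets, and its ash lies below my estimate.

    Q + L → Z + L, rate k1*[L]*[Q] (k = 27.8 M⁻¹ min⁻¹)
    Q + J → L + Z (k = 24.0 M⁻¹ min⁻¹)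
    L + E → D (k = 5.35 M⁻¹ min⁻¹)
    2 J → G (k = 144 M⁻¹ min⁻¹)

The flask gives birch, with birch at 16.4 and ash at 5.55, each above its floor. In ash, J went by Q + J at 0.27 of its rate by 2 J at the start, and by 15.0 min J stood at 0.828% of its charge, with G at 0.00110 M. Q + L ran on: at 12.0 min it gave Q a half-life of 19 min, against 9.3 h by Q + J. Ash's living ends at 30.0 min come to 0.329 per J charged, under the ceiling 0.588. Its neighbour with 0.0030 M of Q reaches length 2.29, with 0.132 living ends per J charged.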